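**Retrosynthetic overview**
1. Daucane numbering is used (ring A = C1–C5, ring B = C1, C5–C10; β = face of the C1 methyl). The target is traced back through late acylations (C2/C10 acetates, C6 angelate), hydroxyl-directed 8α,9α-epoxidation and isopropyl addition to a C4 ketone to a trans-fused ring A/ring B boronate with C8=C9 and C6–B.
2. Key disconnection: the C5–C6 and C7–C8 bonds of ring B are cut together. A vinyl unit (C6–C7) is stitched between a C5 secondary boronate on ring A and a C8 alkenyl iodide by an intramolecular palladium-catalysed conjunctive cross-coupling (formal [5+2] annulation).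
3. Enabling feature: in ring B the oxygen-bearing C6 lies between the ring-fusion carbon C5 and the C7 methylene, which is allylic to C8=C9 (the alkene latent in the 8,9-epoxide). This O–C6–C7–C8(sp2) array is the R–CH(B)–CH2–alkenyl pattern left by a 1,2-metallate shift on a vinylboron ate complex, and C5, as a ring A carbon, can carry boron as a defined stereocentre.
4. The cyclisation precursor comes from (R)-4-silyloxy-2-methylcyclopentenone, B2pin2 and (Z)-3-iodobut-2-enal by copper-catalysed conjugate borylation/aldol (C5–B, quaternary C1, C10–O), then CBS and chelation-controlled reductions for C10 and C2.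
5. Ring order: ring A (chiral cyclopentenone), then ring B (key step), then the oxirane last.

Key step: step 10

Convention: C15 = methyl on C1, C14 = methyl on C8; α = face opposite to C15; Bpin = 4,4,5,5-tetramethyl-1,3,2-dioxaborolan-2-yl; TBS = tert-butyldimethylsilyl.
Assumption: one enantiomer of MandyPhos is matched to the 6α-boronate; that enantiomer is chosen by trial.
Assumption: in the CBS step the quaternary C1 acts as the large substituent of the C10 ketone.

**Step 1**
Reactants: 1 (R)-4-(tert-butyldimethylsilyloxy)cyclopent-2-en-1-one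
Product: 2 (R)-4-(tert-butyldimethylsilyloxy)-2-iodocyclopent-2-en-1-one
Conditions: I2, pyridine, CH2Cl2, 0 °C to rt
Reagents that add atoms: iodine, [I][I]
Why: α-iodination of the enone by the pyridine addition–iodination–elimination sequence (Baylis–Hillman-type mechanism) installs the handle for the C15 methyl without touching the C4 stereocentre.

**Step 2**
Reactants: 2 (R)-4-(tert-butyldimethylsilyloxy)-2-iodocyclopent-2-en-1-one
Product: 3 (R)-4-(tert-butyldimethylsilyloxy)-2-methylcyclopent-2-en-1-one
Conditions: SnMe4, PdCl2(PhCN)2 (5 mol %), AsPh3, CuI, NMP, 60 °C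
Reagents that add atoms: tetramethylstannane, C[Sn](C)(C)C
Why: Stille cross-coupling of the α-iodoenone under neutral conditions introduces the future C15 methyl and avoids base-induced β-elimination of the silyloxy group.

**Step 3**
Reactants: 4 but-2-yn-1-ol
Product: 5 (Z)-3-iodobut-2-en-1-ol
Conditions: NaAlH2(OCH2CH2OMe)2 (Red-Al), THF, 0 °C to rt; then I2, −78 °C to 0 °C
Reagents that add atoms: iodine, [I][I]
Why: hydroxyl-directed trans-hydroalumination of the propargylic alcohol followed by iodinolysis with retention gives the (Z)-iodoalkene, which fixes the cis relation of C7 and C10 across the future C8=C9 bond.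

**Step 4**
Reactants: 5 (Z)-3-iodobut-2-en-1-ol
Product: 6 (Z)-3-iodobut-2-enal
Conditions: MnO2, CH2Cl2, rt, dark
Reagents that add atoms: none
Why: heterogeneous MnO2 oxidation of the allylic alcohol stops at the enal and, being neutral, should not isomerise the (Z)-alkene.

**Step 5**
Reactants: 3 (R)-4-(tert-butyldimethylsilyloxy)-2-methylcyclopent-2-en-1-one; 6 (Z)-3-iodobut-2-enal
Product: 8 aldol adduct (ring A C2 ketone with 1β-methyl; 1α-CH(OH)CH=C(Me)I side chain; 4α-OTBS; 5β-Bpin), via boron enolate 7 (not isolated)
Conditions: B2pin2 (1.0 equiv), CuCl (5 mol %), Xantphos (5 mol %), NaOtBu (10 mol %), THF, 0 °C; then 6, −78 to −20 °C; aq NH4Cl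
Reagents that add atoms: bis(pinacolato)diboron, CC1(C)OB(OC1(C)C)B1OC(C)(C)C(C)(C)O1
Why: tandem copper-catalysed conjugate borylation–aldol reaction, in which boryl copper adds to C5 anti to the C4 silyloxy group, the aprotic medium leaves boron enolate 7, and the aldehyde adds to C1 anti to the new C5–B bond so that C15 ends cis to boron on the quaternary carbon (a closed transition state is expected to give mainly the 10-epi carbinol, which does not matter because step 6 removes this centre).

**Step 6**
Reactants: 8 aldol adduct
Product: 9 2,10-diketone (1α-[(Z)-3-iodobut-2-enoyl] ring A ketone)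
Conditions: MnO2, CH2Cl2, rt
Reagents that add atoms: none
Why: allylic alcohol oxidation gives the non-enolisable 2,10-diketone and converges any C10 epimers under neutral conditions, which the β-silyloxy ketone requires.

**Step 7**
Reactants: 9 2,10-diketone
Product: 10 C10 allylic alcohol with target configuration at C10 (C2 ketone kept)
Conditions: (S)-2-methyl-CBS-oxazaborolidine (0.5 equiv), catecholborane (1.5 equiv), toluene, −78 °C
Reagents that add atoms: none
Why: Corey–Bakshi–Shibata reduction, in which the oxazaborolidine–catecholborane system at −78 °C should reduce the conjugated C10 ketone in preference to the hindered ring ketone and, with the quaternary C1 as the large group, the (S)-catalyst delivers hydride to the face that gives the C10 configuration of the target (reagent control).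

**Step 8**
Reactants: 10 C10 allylic alcohol with C2 ketone
Product: 11 syn-2α,10-diol
Conditions: Et2BOMe, THF/MeOH (4:1), −78 °C; NaBH4; repeated evaporation from MeOH (no peroxide)
Reagents that add atoms: none
Why: Narasaka–Prasad reduction, in which the C10 hydroxyl and the C2 ketone are tied in a diethylboron chelate on the α-face and borohydride attacks externally from the β-face, giving the 1,3-syn diol with the 2α-hydroxyl.

**Step 9**
Reactants: 11 syn-2α,10-diol
Product: 12 2,10-acetonide (cyclisation precursor with C5–Bpin and the (Z)-alkenyl iodide)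
Conditions: Me2C(OMe)2, PPTS (cat.), CH2Cl2, rt
Reagents that add atoms: 2,2-dimethoxypropane, COC(C)(C)OC
Why: acid-catalysed transketalisation converts the syn-1,3-diol into its six-membered acetonide, which removes all acidic protons before the organomagnesium step and is orthogonal to the silyl ether.

**Step 10**
Reactants: 12 2,10-acetonide
Product: 14 trans-fused bicyclic 6α-pinacolboronate (ring B closed; C8=C9; 2α,10α-acetonide; 4α-OTBS), via vinylboron ate complex 13 (not isolated)
Conditions: CH2=CHMgBr (1.05 equiv), THF, 0 °C to rt; then NaOTf, Pd(OAc)2 (5 mol %), MandyPhos [1,1'-bis(bis(4-methoxy-3,5-dimethylphenyl)phosphino)-2,2'-bis(α-(dimethylamino)benzyl)ferrocene] (6 mol %, the enantiomer that delivers 14), THF/DMSO, 60 °C, 0.01 M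
Reagents that add atoms: vinylmagnesium bromide, C=C[Mg]Br
Why: Proposed new method: vinylmagnesium bromide adds to the C5 boronate to give the four-coordinate vinylboron ate complex 13; zerovalent palladium inserts into the C8–I bond, NaOTf removes iodide, the cationic alkenyl divalent palladium binds the boron-bound vinyl group and triggers a 1,2-metallate shift of C5 from boron to C6 anti to palladium, and C7–C8 reductive elimination from the eight-membered palladacycle releases 14. The closest known reaction type is the intermolecular palladium/MandyPhos-catalysed conjunctive cross-coupling of vinylboron ate complexes with alkenyl halides or triflates; the new element is that the electrophile is tethered, so the vinyl unit is inserted between C5 and C8 of one molecule. Ring B is closed as a formal [5+2] annulation, the seven-membered ring forming in the C(sp3)–C(sp2) reductive elimination (endo with respect to the vinyl group). C5 keeps its configuration because the metallate shift is stereoretentive at the migrating carbon, so the trans ring fusion is inherited from the trans arrangement of C5–B and C1–C10 on ring A; the new C6 stereocentre is set by the face of the vinyl group that the ligated palladium engages, that is by the chiral ligand together with the conformational bias of the forming trans-fused ring. The step needs the conjunctive pathway to beat direct vinyl transfer to palladium, β-hydride elimination and oligomerisation; the wide-bite-angle ligand, the halide scavenger, high dilution, the (Z)-geometry of the iodoalkene and the syn acetonide that holds C10 close to C5 are meant to secure this.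

**Step 11**
Reactants: 14 bicyclic 6α-pinacolboronate with 4α-OTBS
Product: 15 bicyclic 6α-pinacolboronate with free 4α-hydroxyl
Conditions: Bu4NF, AcOH, THF, 0 °C to rt
Reagents that add atoms: none
Why: fluoride-mediated desilylation frees the C4 alcohol, and the alkyl pinacol boronate and the acetonide are expected to tolerate buffered fluoride.

**Step 12**
Reactants: 15 bicyclic boronate with 4α-hydroxyl
Product: 16 bicyclic 6α-pinacolboronate C4 ketone
Conditions: Dess–Martin periodinane, NaHCO3, CH2Cl2, 0 °C to rt
Reagents that add atoms: none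
Why: Dess–Martin oxidation under buffered conditions gives the C4 ketone, the C–B bond survives, and the absence of base protects the C5 stereocentre that is now α to the ketone.

**Step 13**
Reactants: 16 bicyclic boronate C4 ketone
Product: 17 6α-hydroxy C4 ketone
Conditions: NaBO3·4H2O, THF/H2O (1:1), rt
Reagents that add atoms: sodium perborate, [Na+].[O-]OB=O
Why: mild perborate oxidation of the secondary boronate replaces boron by hydroxyl with retention, so the 6α-alcohol appears only now and C6 needed no protecting group while C4 was adjusted.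

**Step 14**
Reactants: 17 6α-hydroxy C4 ketone
Product: 18 2α,10α-(isopropylidenedioxy)-trans-dauc-8-ene-4β,6α-diol
Conditions: iPrMgCl (4 equiv), LaCl3·2LiCl (1.1 equiv), THF, −20 to 0 °C
Reagents that add atoms: isopropylmagnesium chloride, CC(C)[Mg]Cl
Why: lanthanum-promoted Grignard 1,2-addition suppresses enolisation and β-hydride reduction, the C6 alkoxide chelates the metal on the β-face, and the isopropyl group enters C4 from the α-face, anti to the C5–C6 bond and to C15, giving the 4β-tertiary alcohol.

**Step 15**
Reactants: 18 4β,6α-diol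
Product: 19 6α-angeloyloxy-2α,10α-(isopropylidenedioxy)-trans-dauc-8-en-4β-ol
Conditions: angelic acid, 2,4,6-Cl3C6H2COCl, Et3N, toluene, rt; then 18, 75 °C
Reagents that add atoms: angelic acid ((Z)-2-methylbut-2-enoic acid), C/C=C(/C)C(=O)O
Why: Yamaguchi-type mixed-anhydride esterification acylates the secondary C6 hydroxyl and leaves the tertiary C4 hydroxyl, and this activation mode is the usual way to keep the (Z)-geometry of angelic acid.

**Step 16**
Reactants: 19 6α-angelate acetonide
Product: 20 6α-angeloyloxy-trans-dauc-8-ene-2α,4β,10α-triol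
Conditions: AcOH/H2O (4:1), 40 °C
Reagents that add atoms: none
Why: mild aqueous acid hydrolysis of the acetonide releases the 2,10-diol without transesterifying the angelate or ionising the tertiary alcohol.

**Step 17**
Reactants: 20 triol
Product: 21 6α-angeloyloxy-8α,9α-epoxy-trans-daucane-2α,4β,10α-triol
Conditions: VO(acac)2 (5 mol %), t-BuOOH (1.5 equiv), CH2Cl2, 0 °C to rt
Reagents that add atoms: tert-butyl hydroperoxide, CC(C)(C)OO
Why: vanadium-catalysed hydroxyl-directed epoxidation delivers the peroxide oxygen from the vanadate ester of the allylic 10α-hydroxyl to the same face of the C8=C9 alkene, setting C8 and C9 as the 8α,9α-epoxide, while the electron-poor angelate alkene is not attacked.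

**Step 18**
Reactants: 21 epoxy triol
Product: 22 2α,10α-diacetoxy-6α-angeloyloxy-8α,9α-epoxy-trans-daucan-4β-ol (target)
Conditions: Ac2O, pyridine, DMAP (cat.), CH2Cl2, 0 °C to rt
Reagents that add atoms: acetic anhydride, CC(=O)OC(C)=O
Why: DMAP-catalysed acetylation esterifies the two secondary hydroxyls at C2 and C10, while the hindered tertiary C4 hydroxyl should not react under these conditions.

**Compound list**
1 | (R)-4-(tert-butyldimethylsilyloxy)cyclopent-2-en-1-one | O=C1C[C@@H](O[Si](C)(C)C(C)(C)C)C=C1 | starting material
2 | (R)-4-(tert-butyldimethylsilyloxy)-2-iodocyclopent-2-en-1-one | O=C1C[C@@H](O[Si](C)(C)C(C)(C)C)C=C1I | intermediate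
3 | (R)-4-(tert-butyldimethylsilyloxy)-2-methylcyclopent-2-en-1-one | O=C1C[C@@H](O[Si](C)(C)C(C)(C)C)C=C1C | intermediate
4 | but-2-yn-1-ol | CC#CCO | starting material
5 | (Z)-3-iodobut-2-en-1-ol | C/C(I)=C/CO | intermediate
6 | (Z)-3-iodobut-2-enal | C/C(I)=C/C=O | intermediate
7 | boron enolate: 1-methyl-2-(pinacolboryloxy)-4α-(TBS-oxy)-5β-(pinacolboryl)cyclopent-1-ene (daucane numbering) | CC1=C(OB2OC(C)(C)C(C)(C)O2)C[C@@H](O[Si](C)(C)C(C)(C)C)[C@@H]1B3OC(C)(C)C(C)(C)O3 | intermediate (not isolated)
8 | aldol adduct: 1β-methyl-1α-[(Z)-1-hydroxy-3-iodobut-2-enyl]-4α-(TBS-oxy)-5β-(pinacolboryl)cyclopentan-2-one, drawn as the expected 10-epimer | C/C(I)=C/[C@H](O)[C@@]1(C)C(=O)C[C@@H](O[Si](C)(C)C(C)(C)C)[C@@H]1B2OC(C)(C)C(C)(C)O2 | intermediate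
9 | 2,10-diketone: 1β-methyl-1α-[(Z)-3-iodobut-2-enoyl]-4α-(TBS-oxy)-5β-(pinacolboryl)cyclopentan-2-one | C/C(I)=C/C(=O)[C@@]1(C)C(=O)C[C@@H](O[Si](C)(C)C(C)(C)C)[C@@H]1B2OC(C)(C)C(C)(C)O2 | intermediate
10 | C10 allylic alcohol (target configuration at C10) of the ring A C2 ketone | C/C(I)=C/[C@@H](O)[C@@]1(C)C(=O)C[C@@H](O[Si](C)(C)C(C)(C)C)[C@@H]1B2OC(C)(C)C(C)(C)O2 | intermediate
11 | syn-2α,10-diol (ring A: 1β-Me, 2α-OH, 4α-OTBS, 5β-Bpin; side chain CH(OH)CH=C(Me)I, Z) | C/C(I)=C/[C@@H](O)[C@@]1(C)[C@@H](O)C[C@@H](O[Si](C)(C)C(C)(C)C)[C@@H]1B2OC(C)(C)C(C)(C)O2 | intermediate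
12 | 2,10-O-isopropylidene acetal (acetonide) of 11 | C/C(I)=C/[C@@H](O3)[C@@]1(C)[C@@H](OC3(C)C)C[C@@H](O[Si](C)(C)C(C)(C)C)[C@@H]1B2OC(C)(C)C(C)(C)O2 | intermediate
13 | bromomagnesium vinylboron ate complex of 12 (vinyl on the C5 boron) | C/C(I)=C/[C@@H](O3)[C@@]1(C)[C@@H](OC3(C)C)C[C@@H](O[Si](C)(C)C(C)(C)C)[C@@H]1[B-]2(C=C)OC(C)(C)C(C)(C)O2.[Mg+]Br | intermediate (not isolated)
14 | trans-fused ring A/ring B boronate: 1β-Me, 8-Me, C8=C9, 6α-Bpin, 4α-OTBS, 2α,10α-acetonide, H5α | CC1(C)OB(OC1(C)C)[C@H]2CC(C)=C[C@@H](O3)[C@@]4(C)[C@@H](OC3(C)C)C[C@@H](O[Si](C)(C)C(C)(C)C)[C@H]24 | intermediate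
15 | as 14 with free 4α-hydroxyl | CC1(C)OB(OC1(C)C)[C@H]2CC(C)=C[C@@H](O3)[C@@]4(C)[C@@H](OC3(C)C)C[C@@H](O)[C@H]24 | intermediate
16 | as 14 with C4 ketone | CC1(C)OB(OC1(C)C)[C@H]2CC(C)=C[C@@H](O3)[C@@]4(C)[C@@H](OC3(C)C)CC(=O)[C@H]24 | intermediate
17 | 6α-hydroxy C4 ketone (2α,10α-acetonide, C8=C9) | O[C@H]1CC(C)=C[C@@H](O3)[C@@]2(C)[C@@H](OC3(C)C)CC(=O)[C@H]12 | intermediate
18 | 2α,10α-(isopropylidenedioxy)-trans-dauc-8-ene-4β,6α-diol | O[C@H]1CC(C)=C[C@@H](O3)[C@@]2(C)[C@@H](OC3(C)C)C[C@@](O)(C(C)C)[C@H]12 | intermediate
19 | 6α-angeloyloxy-2α,10α-(isopropylidenedioxy)-trans-dauc-8-en-4β-ol | C/C=C(/C)C(=O)O[C@H]1CC(C)=C[C@@H](O3)[C@@]2(C)[C@@H](OC3(C)C)C[C@@](O)(C(C)C)[C@H]12 | intermediate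
20 | 6α-angeloyloxy-trans-dauc-8-ene-2α,4β,10α-triol | C/C=C(/C)C(=O)O[C@H]1CC(C)=C[C@@H](O)[C@@]2(C)[C@@H](O)C[C@@](O)(C(C)C)[C@H]12 | intermediate
21 | 6α-angeloyloxy-8α,9α-epoxy-trans-daucane-2α,4β,10α-triol | C/C=C(/C)C(=O)O[C@H]1C[C@@]2(C)O[C@H]2[C@@H](O)[C@@]2(C)[C@@H](O)C[C@@](O)(C(C)C)[C@H]12 | intermediate
22 | 2α,10α-diacetoxy-6α-angeloyloxy-8α,9α-epoxy-trans-daucan-4β-ol (CNP0170993.1) | C/C=C(/C)C(=O)O[C@H]1C[C@@]2(C)O[C@H]2[C@@H](OC(C)=O)[C@@]2(C)[C@@H](OC(C)=O)C[C@@](O)(C(C)C)[C@H]12 | target

Total step count: 18
Longest linear sequence: 16 steps (steps 1, 2 and 5 to 18)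

**Steps most likely to fail**

Step 10 (proposed new method). The ring-forming metallate shift may be outrun by direct transfer of the vinyl group from boron to palladium, by β-hydride elimination or by oligomerisation. The hindered secondary C5 group may also fail to migrate, or the vinyl face may be engaged with poor selectivity at C6. The fallback sets out from 12 and comes back at 14, forming the two bonds by known reactions. Compound 12 is hydrodeiodinated (Pd(PPh3)4, Bu3SnH, THF, rt) with retention of alkene geometry to the (E)-propenyl compound F1. F1 is then homologated by lithiation–borylation: 3-methylbut-3-en-1-yl N,N-diisopropylcarbamate is lithiated with s-BuLi/(+)-sparteine (Et2O, −78 °C), F1 is added, and the ate complex is warmed with MgBr2·OEt2. The 1,2-metallate rearrangement forms C5–C6 with retention at C5 and reagent control at C6, giving the homoallylic 6α-boronate F2, which already carries C7 and the C8 isopropenyl group. Ring-closing metathesis of F2 (second-generation Grubbs catalyst, RuCl2(H2IMes)(PCy3)(=CHPh), CH2Cl2, 40 °C) forms C8=C9 with loss of propene and gives 14.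

Step 5. The boryl copper species may attack the aldehyde or the alkenyl iodide of 6, and the boron enolate may be trapped incompletely. The fallback sets out from 3 and comes back at 8, separating borylation from the aldol event. Compound 3 is treated with a stoichiometric boryl copper reagent (CuCl, NaOtBu, B2pin2, 1:1:1, THF, 0 °C) and the copper enolate is silylated with Me3SiCl to give the isolable trimethylsilyl enol ether F3, which is freed from copper and diboron residues. A separate Mukaiyama aldol reaction of F3 with 6 (BF3·OEt2, CH2Cl2, −78 °C) gives 8; either C10 epimer serves, since step 6 converges them.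

Step 14. The hindered C4 ketone may be enolised (which would also endanger C5) or reduced by β-hydride transfer from the isopropyl reagent instead of undergoing addition. The fallback sets out from 17 and comes back at 18. The smaller sp2 nucleophile 2-propenylmagnesium bromide, which cannot transfer hydride, is added with CeCl3 (THF, −78 °C) to give the isopropenyl carbinol F4. Chemoselective hydrogenation of its 1,1-disubstituted alkene (H2, RhCl(PPh3)3, benzene, rt) leaves the trisubstituted C8=C9 alkene and gives 18.

**Further compounds**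
F1 | step 10 | (E)-propenyl analogue of 12 (iodine replaced by hydrogen) | C/C=C/[C@@H](O3)[C@@]1(C)[C@@H](OC3(C)C)C[C@@H](O[Si](C)(C)C(C)(C)C)[C@@H]1B2OC(C)(C)C(C)(C)O2
F2 | step 10 | homologated 6α-boronate: C5–CH(Bpin)–CH2–C(Me)=CH2 on ring A, (E)-propenyl on C10, acetonide and 4α-OTBS kept | C/C=C/[C@@H](O3)[C@@]1(C)[C@@H](OC3(C)C)C[C@@H](O[Si](C)(C)C(C)(C)C)[C@@H]1[C@H](CC(C)=C)B2OC(C)(C)C(C)(C)O2
F3 | step 5 | trimethylsilyl enol ether: 1-methyl-2-(trimethylsilyloxy)-4α-(TBS-oxy)-5β-(pinacolboryl)cyclopent-1-ene | CC1=C(O[Si](C)(C)C)C[C@@H](O[Si](C)(C)C(C)(C)C)[C@@H]1B2OC(C)(C)C(C)(C)O2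
F4 | step 14 | isopropenyl carbinol: 4α-(prop-1-en-2-yl) analogue of 18 (4β-OH, 6α-OH, acetonide) | O[C@H]1CC(C)=C[C@@H](O3)[C@@]2(C)[C@@H](OC3(C)C)C[C@@](O)(C(C)=C)[C@H]12
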